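Everything rests on cutting the cyclohexene ring at C1–C2 and C5–C6. In the target ring the stereogenic C1 is flanked by the quaternary C6 (two methyls) and by the methyl-substituted C2. Piperylene and prenal deliver exactly this 1,2,6-array when they combine with ortho regiochemistry; the only mismatch is a ring olefin at C3=C4 instead of C2=C3. A catalytic enantioselective [4+2] cycloaddition therefore forms the six-membered ring, the quaternary carbon and the permanent C1 stereocentre in one operation from two purchased achiral C5 compounds, (E)-penta-1,3-diene and 3-methylbut-2-enal. Reduction, olefin migration, sulfone formation and alkylation with a C10 allylic bromide bearing the protected butenediol finish the skeleton.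

Key step: step 1

Assumption: the sense of induction in step 1 is assigned from the formyl C–H···O binding model of oxazaborolidinium–enal complexes, which predicts the (1R) adduct from the (S)-diphenylprolinol-derived catalyst; if the adduct proves antipodal, the mirror-image catalyst is used in the same way.

**Step 1**
Reactants: 1 (E)-penta-1,3-diene; 2 3-methylbut-2-enal
Product: 3 (1R,2R)-2,6,6-trimethylcyclohex-3-ene-1-carbaldehyde
Conditions: (S)-o-tolyl-CBS oxazaborolidine/Tf2NH (20 mol%), 1 (5 equiv), CH2Cl2, −78 → −40 °C; cold aq NaHCO3; crude used at once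
Reagents that add atoms: none
Why: Proposed new method: the cationic boron binds the formyl oxygen of 2 (s-trans enal, formyl C–H···O contact to the ring oxygen, C=C stacked over the neighbouring aryl group), lowering the LUMO enough for a concerted but asynchronous [4+2] addition in which the CH2 terminus of 1 bonds ahead to the β,β-dimethyl carbon and the methyl-bearing terminus follows at the α-carbon; the closest known reaction types are achiral Lewis-acid Diels–Alder additions of piperylene to β,β-dimethyl enones and oxazaborolidinium-catalysed cycloadditions of less substituted enals. The six-membered ring is closed by this suprafacial cycloaddition itself, both σ-bonds (C1–C2 and C5–C6 of 3) arising in the single step. C1 is controlled by the catalyst, whose aryl group blocks one enal face so that the diene adds to the open face (predicted to lead to 1R with the S catalyst); C2 is set relative to C1 by the endo orientation of the activated formyl group (cis adduct), and because C2 is erased in step 3 any exo adduct formed on the same enal face converges on the same material. The step needs ortho regioselectivity, secured by the large HOMO coefficient at the unsubstituted diene terminus matching the large LUMO coefficient at the enal β-carbon, and enal-face selectivity, which rests on the catalyst alone. The adduct is kept cold, base-free and unpurified, since epimerisation at C1 would become loss of enantiopurity once C2 is removed.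

**Step 2**
Reactants: 3 (1R,2R)-2,6,6-trimethylcyclohex-3-ene-1-carbaldehyde
Product: 4 [(1R,2R)-2,6,6-trimethylcyclohex-3-en-1-yl]methanol
Conditions: NaBH4, MeOH, −20 → 0 °C
Reagents that add atoms: none
Why: Borohydride reduction of the aldehyde is fast under these mild conditions and removes the only epimerisable position next to C1, so both ring stereocentres are carried through unchanged.

**Step 3**
Reactants: 4 [(1R,2R)-2,6,6-trimethylcyclohex-3-en-1-yl]methanol
Product: 5 [(1S)-2,6,6-trimethylcyclohex-2-en-1-yl]methanol ((S)-α-cyclogeraniol)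
Conditions: RhCl3·3H2O (5 mol%), EtOH, 80 °C, stopped when 4 is consumed
Reagents that add atoms: none
Why: Transition-metal hydride olefin isomerisation (Rh–H formed in ethanol) should add across C3=C4 with Rh at C3 and eliminate the syn C2–H to give the more stable trisubstituted C2=C3 olefin, while further migration to C1=C2 would need a tertiary alkyl–rhodium next to C1 and is kinetically disfavoured; C2 ceases to be stereogenic and C1 is untouched, its descriptor changing from R to S only because the sp2 C2 now outranks C6.

**Step 4**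
Reactants: 5 [(1S)-2,6,6-trimethylcyclohex-2-en-1-yl]methanol
Product: 6 {[(1S)-2,6,6-trimethylcyclohex-2-en-1-yl]methyl}(phenyl)sulfane
Conditions: PhSSPh, n-Bu3P, pyridine, rt → 50 °C
Reagents that add atoms: diphenyl disulfide, c1ccccc1SSc1ccccc1
Why: In the Hata reaction the alcohol is activated as an alkoxyphosphonium salt and displaced by thiophenolate in an SN2 reaction at the primary carbon, a process that tolerates β-branched primary alcohols and does not involve C1.

**Step 5**
Reactants: 6 {[(1S)-2,6,6-trimethylcyclohex-2-en-1-yl]methyl}(phenyl)sulfane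
Product: 7 {[(1S)-2,6,6-trimethylcyclohex-2-en-1-yl]methanesulfonyl}benzene
Conditions: (NH4)6Mo7O24·4H2O (10 mol%), 30% H2O2, EtOH, 0 °C → rt
Reagents that add atoms: hydrogen peroxide, OO
Why: Molybdate-catalysed peroxide oxidation takes a sulfide to the sulfone much faster than the peroxomolybdate epoxidises a trisubstituted olefin, so the ring olefin and C1 should be unaffected.

**Step 6**
Reactants: 8 5-bromo-2-methylpent-2-ene; 9 but-2-yne-1,4-diol
Product: 12 (2E)-2-(4-methylpent-3-en-1-yl)but-2-ene-1,4-diol, via homoprenylmagnesium bromide 10 (not isolated), via oxamagnesacycle adduct 11 (not isolated)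
Conditions: 8, Mg, THF, 40 °C (3.3 equiv of 10); 9, THF, 0 °C; CuI (10 mol%), rt → 40 °C; sat. aq NH4Cl
Reagents that add atoms: none
Why: Copper-catalysed anti-carbomagnesiation of the propargylic dialkoxide (two equivalents of Grignard reagent act as base) delivers the alkyl group to one alkyne carbon and magnesium to the other within a five-membered O–Mg chelate, which forces alkyl and magnesium trans, so that protonolysis gives the olefin with the two CH2OH groups trans, as the target requires.

**Step 7**
Reactants: 12 (2E)-2-(4-methylpent-3-en-1-yl)but-2-ene-1,4-diol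
Product: 13 (2E)-1,4-bis[(tert-butyldimethylsilyl)oxy]-2-(4-methylpent-3-en-1-yl)but-2-ene
Conditions: TBSCl (2.3 equiv), imidazole, DMF, rt
Reagents that add atoms: tert-butyldimethylsilyl chloride, CC(C)(C)[Si](C)(C)Cl
Why: Imidazole-promoted silylation of the two primary allylic alcohols gives ethers that survive the selenium oxidation, the lithiated sulfone and the amalgam reduction.

**Step 8**
Reactants: 13 (2E)-1,4-bis[(tert-butyldimethylsilyl)oxy]-2-(4-methylpent-3-en-1-yl)but-2-ene
Product: 14 (2E,6E)-8-[(tert-butyldimethylsilyl)oxy]-6-{[(tert-butyldimethylsilyl)oxy]methyl}-2-methylocta-2,6-dien-1-ol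
Conditions: SeO2 (0.5 equiv), t-BuOOH (3 equiv), salicylic acid (cat.), CH2Cl2, rt; run to partial conversion, 13 recycled
Reagents that add atoms: tert-butyl hydroperoxide, CC(C)(C)OO (oxygen relayed through catalytic selenium dioxide, O=[Se]=O)
Why: Sharpless selenium dioxide allylic oxidation (ene reaction then [2,3]-sigmatropic shift) attacks the electron-rich terminal trisubstituted olefin rather than the olefin deactivated by two allylic oxygens, and places the hydroxyl on the (E)-methyl group, setting the (E)-geometry of the future C6=C7 bond.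

**Step 9**
Reactants: 14 (2E,6E)-8-[(tert-butyldimethylsilyl)oxy]-6-{[(tert-butyldimethylsilyl)oxy]methyl}-2-methylocta-2,6-dien-1-ol
Product: 15 (2E,6E)-1-bromo-8-[(tert-butyldimethylsilyl)oxy]-6-{[(tert-butyldimethylsilyl)oxy]methyl}-2-methylocta-2,6-diene
Conditions: CBr4, PPh3, CH2Cl2, −20 → 0 °C
Reagents that add atoms: carbon tetrabromide, BrC(Br)(Br)Br
Why: The Appel reaction converts the primary allylic alcohol to the bromide by SN2 displacement of the oxyphosphonium group at low temperature, without allylic transposition and without touching the silyl ethers.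

**Step 10**
Reactants: 7 {[(1S)-2,6,6-trimethylcyclohex-2-en-1-yl]methanesulfonyl}benzene; 15 (2E,6E)-1-bromo-8-[(tert-butyldimethylsilyl)oxy]-6-{[(tert-butyldimethylsilyl)oxy]methyl}-2-methylocta-2,6-diene
Product: 17 (2E,6E)-1-[(tert-butyldimethylsilyl)oxy]-3-{[(tert-butyldimethylsilyl)oxy]methyl}-7-methyl-9-(phenylsulfonyl)-9-[(1S)-2,6,6-trimethylcyclohex-2-en-1-yl]nona-2,6-diene (epimers at C9), via lithiated sulfone 16 (not isolated)
Conditions: n-BuLi (1.05 equiv), THF, −78 °C; DMPU, then 15, −78 → −20 °C
Reagents that add atoms: none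
Why: Alkylation of the α-sulfonyl carbanion by SN2 attack on the primary allylic bromide is the established way of extending cyclogeranyl sulfones; only the sulfone α-hydrogen is removed by one equivalent of base, so C1 is safe, and the new C9 centre forms as an inconsequential epimer mixture that is erased in step 11.

**Step 11**
Reactants: 17 the coupled sulfone
Product: 18 (2E,6E)-1-[(tert-butyldimethylsilyl)oxy]-3-{[(tert-butyldimethylsilyl)oxy]methyl}-7-methyl-9-[(1S)-2,6,6-trimethylcyclohex-2-en-1-yl]nona-2,6-diene
Conditions: 6% Na(Hg), Na2HPO4, MeOH–THF, −20 °C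
Reagents that add atoms: none
Why: Reductive desulfonylation by electron transfer from buffered sodium amalgam cleaves the alkyl C–S bond and protonates the resulting carbanion, with no β-leaving group available for elimination and with olefins and silyl ethers inert.

**Step 12**
Reactants: 18 the bis-silyl ether
Product: 19 (2E)-2-{(3E)-4-methyl-6-[(1S)-2,6,6-trimethylcyclohex-2-en-1-yl]hex-3-en-1-yl}but-2-ene-1,4-diol
Conditions: TBAF, THF, 0 °C → rt
Reagents that add atoms: none
Why: Fluoride-mediated desilylation frees both primary alcohols under conditions that leave the three olefins and C1 unchanged.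

**Step 13**
Reactants: 19 the diol
Product: 20 (2E,6E)-3-(acetoxymethyl)-7-methyl-9-[(1S)-2,6,6-trimethylcyclohex-2-en-1-yl]nona-2,6-dien-1-yl acetate (target)
Conditions: Ac2O, pyridine, DMAP (cat.), CH2Cl2, 0 °C → rt
Reagents that add atoms: acetic anhydride, CC(=O)OC(C)=O
Why: DMAP-catalysed acylation of the two unhindered primary allylic alcohols should be complete under mild, non-acidic conditions that cannot move the ring olefin.

**Compound list**

1 | (E)-penta-1,3-diene | C/C=C/C=C | starting material
2 | 3-methylbut-2-enal | CC(C)=CC=O | starting material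
3 | (1R,2R)-2,6,6-trimethylcyclohex-3-ene-1-carbaldehyde (cis) | O=C[C@@H]1[C@H](C)C=CCC1(C)C | intermediate
4 | [(1R,2R)-2,6,6-trimethylcyclohex-3-en-1-yl]methanol | OC[C@@H]1[C@H](C)C=CCC1(C)C | intermediate
5 | [(1S)-2,6,6-trimethylcyclohex-2-en-1-yl]methanol | OC[C@@H]1C(C)=CCCC1(C)C | intermediate
6 | {[(1S)-2,6,6-trimethylcyclohex-2-en-1-yl]methyl}(phenyl)sulfane | c1ccccc1SC[C@@H]2C(C)=CCCC2(C)C | intermediate
7 | {[(1S)-2,6,6-trimethylcyclohex-2-en-1-yl]methanesulfonyl}benzene | O=S(=O)(C[C@@H]1C(C)=CCCC1(C)C)c2ccccc2 | intermediate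
8 | 5-bromo-2-methylpent-2-ene | CC(C)=CCCBr | starting material
9 | but-2-yne-1,4-diol | OCC#CCO | starting material
10 | (4-methylpent-3-en-1-yl)magnesium bromide | CC(C)=CCC[Mg]Br | intermediate (not isolated)
11 | oxamagnesacycle adduct (2,5-dihydro-1,2-oxamagnesole with the homoprenyl group at C4 and CH2OMgBr at C3) | CC(C)=CCCC1=C(CO[Mg]Br)[Mg]OC1 | intermediate (not isolated)
12 | (2E)-2-(4-methylpent-3-en-1-yl)but-2-ene-1,4-diol | OC/C=C(\CCC=C(C)C)CO | intermediate
13 | (2E)-1,4-bis[(tert-butyldimethylsilyl)oxy]-2-(4-methylpent-3-en-1-yl)but-2-ene | CC(C)(C)[Si](C)(C)OC/C=C(\CCC=C(C)C)CO[Si](C)(C)C(C)(C)C | intermediate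
14 | (2E,6E)-8-[(tert-butyldimethylsilyl)oxy]-6-{[(tert-butyldimethylsilyl)oxy]methyl}-2-methylocta-2,6-dien-1-ol | CC(C)(C)[Si](C)(C)OC/C=C(\CC/C=C(\C)CO)CO[Si](C)(C)C(C)(C)C | intermediate
15 | (2E,6E)-1-bromo-8-[(tert-butyldimethylsilyl)oxy]-6-{[(tert-butyldimethylsilyl)oxy]methyl}-2-methylocta-2,6-diene | CC(C)(C)[Si](C)(C)OC/C=C(\CC/C=C(\C)CBr)CO[Si](C)(C)C(C)(C)C | intermediate
16 | lithiated sulfone (α-lithio derivative of 7) | [Li]C(S(=O)(=O)c1ccccc1)[C@@H]2C(C)=CCCC2(C)C | intermediate (not isolated)
17 | (2E,6E)-1-[(tert-butyldimethylsilyl)oxy]-3-{[(tert-butyldimethylsilyl)oxy]methyl}-7-methyl-9-(phenylsulfonyl)-9-[(1S)-2,6,6-trimethylcyclohex-2-en-1-yl]nona-2,6-diene (C9 epimers) | CC(C)(C)[Si](C)(C)OC/C=C(\CC/C=C(\C)CC([C@@H]1C(C)=CCCC1(C)C)S(=O)(=O)c2ccccc2)CO[Si](C)(C)C(C)(C)C | intermediate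
18 | (2E,6E)-1-[(tert-butyldimethylsilyl)oxy]-3-{[(tert-butyldimethylsilyl)oxy]methyl}-7-methyl-9-[(1S)-2,6,6-trimethylcyclohex-2-en-1-yl]nona-2,6-diene | CC(C)(C)[Si](C)(C)OC/C=C(\CC/C=C(\C)CC[C@@H]1C(C)=CCCC1(C)C)CO[Si](C)(C)C(C)(C)C | intermediate
19 | (2E)-2-{(3E)-4-methyl-6-[(1S)-2,6,6-trimethylcyclohex-2-en-1-yl]hex-3-en-1-yl}but-2-ene-1,4-diol | OC/C=C(\CC/C=C(\C)CC[C@@H]1C(C)=CCCC1(C)C)CO | intermediate
20 | (2E,6E)-3-(acetoxymethyl)-7-methyl-9-[(1S)-2,6,6-trimethylcyclohex-2-en-1-yl]nona-2,6-dien-1-yl acetate | CC(=O)OC/C=C(\CC/C=C(\C)CC[C@@H]1C(C)=CCCC1(C)C)COC(C)=O | target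

**Step count and risks**

Total steps: 13. Longest linear sequence: 9 steps (steps 1–5, then 10–13); the side chain (steps 6–9) is made in parallel.

**Step 1 (proposed new method).** The hindered, electron-rich β-carbon of the enal may be activated too weakly for turnover at low temperature. The strong Lewis acid may instead oligomerise the diene. Facial discrimination may be poor for a dienophile class the catalyst has not been shown to handle. The aldehyde α-centre may epimerise before reduction.

Fallback, from 1 and 2, returning at 5. The cycloaddition would be run with an achiral Lewis acid (EtAlCl2, CH2Cl2, −20 °C → rt), the established way of driving piperylene onto β,β-dialkyl dienophiles, to give racemic 2,6,6-trimethylcyclohex-3-ene-1-carbaldehyde F1 as a cis/trans mixture. NaBH4 would then give racemic (2,6,6-trimethylcyclohex-3-en-1-yl)methanol F2, and the rhodium conditions of step 3 racemic (2,6,6-trimethylcyclohex-2-en-1-yl)methanol F3, in which only one stereocentre remains. Acylation with (1S)-camphanoyl chloride (pyridine, DMAP) would give the diastereomeric esters [(1S)-2,6,6-trimethylcyclohex-2-en-1-yl]methyl (1S,4R)-camphanate F4 and [(1R)-2,6,6-trimethylcyclohex-2-en-1-yl]methyl (1S,4R)-camphanate F5, to be separated by fractional crystallisation or chromatography. Methanolysis of F4 (K2CO3, MeOH) returns to the route at 5.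

**Step 3.** The hydride catalyst may equilibrate the olefin between C3=C4 and C4=C5 without funnelling cleanly to C2=C3. It may also migrate further into the tetrasubstituted C1=C2 position, which destroys C1.

Fallback, from 4, returning at 7. The shift would be made stoichiometric. The Δ3 olefin would be carried through the conditions of steps 4 and 5 to {[(1R,2R)-2,6,6-trimethylcyclohex-3-en-1-yl]methyl}(phenyl)sulfane F6 and then {[(1R,2R)-2,6,6-trimethylcyclohex-3-en-1-yl]methanesulfonyl}benzene F7. Anti-addition of bromine (CH2Cl2, −78 °C) would give the trans-dibromide {[(1R,2S)-3,4-dibromo-2,6,6-trimethylcyclohexyl]methanesulfonyl}benzene F8. Twofold dehydrobromination (DBU, toluene, 80 °C; LiBr/Li2CO3 in DMF if the second elimination is slow) should give the conjugated diene {[(1R)-2,6,6-trimethylcyclohexa-2,4-dien-1-yl]methanesulfonyl}benzene F9, because a trans-dibromide eliminates outwards towards C2–H and C5–H rather than to a vinyl bromide. Diimide (potassium azodicarboxylate, AcOH, MeOH) should then saturate the disubstituted C4=C5 bond in preference to the trisubstituted C2=C3 bond and return to the route at 7.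

**Step 6.** The dialkoxide is sparingly soluble, so carbometalation may stall. Protonated or reduced by-products may also consume the Grignard reagent.

Fallback, from 9, returning at 13. The olefin geometry would be fixed by hydroalumination instead. Red-Al (THF, 0 °C) then I2 (−78 °C) would convert 9 by trans-hydroalumination and iododealumination into (Z)-2-iodobut-2-ene-1,4-diol F10. TBSCl/imidazole would give (Z)-1,4-bis[(tert-butyldimethylsilyl)oxy]-2-iodobut-2-ene F11. Negishi coupling with (4-methylpent-3-en-1-yl)zinc bromide F12 (from 8, Zn dust, LiCl, THF) under Pd(dppf)Cl2 proceeds with retention at the vinyl iodide and returns to the route at 13.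

**Further compounds**

F1 | step 1 | racemic 2,6,6-trimethylcyclohex-3-ene-1-carbaldehyde (cis/trans mixture) | O=CC1C(C)C=CCC1(C)C
F2 | step 1 | racemic (2,6,6-trimethylcyclohex-3-en-1-yl)methanol (cis/trans mixture) | OCC1C(C)C=CCC1(C)C
F3 | step 1 | racemic (2,6,6-trimethylcyclohex-2-en-1-yl)methanol | OCC1C(C)=CCCC1(C)C
F4 | step 1 | [(1S)-2,6,6-trimethylcyclohex-2-en-1-yl]methyl (1S,4R)-camphanate | O=C(OC[C@@H]1C(C)=CCCC1(C)C)[C@@]23CC[C@@](C)(C(=O)O2)C3(C)C
F5 | step 1 | [(1R)-2,6,6-trimethylcyclohex-2-en-1-yl]methyl (1S,4R)-camphanate | O=C(OC[C@H]1C(C)=CCCC1(C)C)[C@@]23CC[C@@](C)(C(=O)O2)C3(C)C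
F6 | step 3 | {[(1R,2R)-2,6,6-trimethylcyclohex-3-en-1-yl]methyl}(phenyl)sulfane | c1ccccc1SC[C@@H]2[C@H](C)C=CCC2(C)C
F7 | step 3 | {[(1R,2R)-2,6,6-trimethylcyclohex-3-en-1-yl]methanesulfonyl}benzene | O=S(=O)(C[C@@H]1[C@H](C)C=CCC1(C)C)c2ccccc2
F8 | step 3 | {[(1R,2S)-3,4-dibromo-2,6,6-trimethylcyclohexyl]methanesulfonyl}benzene (trans-dibromide, C3/C4 configuration not defined) | O=S(=O)(C[C@@H]1[C@H](C)C(Br)C(Br)CC1(C)C)c2ccccc2
F9 | step 3 | {[(1R)-2,6,6-trimethylcyclohexa-2,4-dien-1-yl]methanesulfonyl}benzene | O=S(=O)(C[C@@H]1C(C)=CC=CC1(C)C)c2ccccc2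
F10 | step 6 | (Z)-2-iodobut-2-ene-1,4-diol | OC/C=C(\I)CO
F11 | step 6 | (Z)-1,4-bis[(tert-butyldimethylsilyl)oxy]-2-iodobut-2-ene | CC(C)(C)[Si](C)(C)OC/C=C(\I)CO[Si](C)(C)C(C)(C)C
F12 | step 6 | (4-methylpent-3-en-1-yl)zinc bromide | CC(C)=CCC[Zn]Br
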